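# Proposed synthesis of 5,7-dihydroxy-2-(5-hydroxy-2,4-dimethoxyphenyl)-3,6,8-trimethoxy-4H-chromen-4-one (CNP0156395.0)

## Analysis of the target

The target is a flavone: a benzo ring A fused to a 4-pyranone ring C, which carries a trioxygenated phenyl ring B at C2. It has no stereocentre. The only stereochemical element met on the way is the geometry of an acyclic enol ether, and that disappears when ring C forms. Ring A is hexasubstituted, with hydroxyls at C5 and C7 alternating with methoxyls at C6 and C8; ring C carries a methoxyl at C3; ring B carries a free hydroxyl at C5' beside methoxyls at C2' and C4'. The sensitive points are the three phenols on electron-rich rings (the oxygens at C5 and C8 stand para and invite oxidation to a quinone), the pyranone, which hard nucleophiles can open at C2, and the five methyl ethers, which must survive whatever unmasks the three hydroxyls. The difficulty is one of differentiation and of acylation. Three of the eight oxygens must end as OH, and the C4–C4a ketone has to sit on a ring whose neighbouring carbons C5 and C8a both carry oxygen, where Friedel–Crafts or Fries chemistry offers poor regiocontrol and risks ether cleavage. The strategy rests on the ortho pair O1–C8a and C4–C4a on ring A, with the C5 oxygen next to C4a. This is the pattern left when a carboxylate oxygen and its own acyl carbon add across the triple bond of a 3-alkoxy aryne. For the C5 oxygen to be the only group flanking that triple bond, C8 must be hydrogen at that stage, so the C8 methoxyl is added afterwards.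

## Retrosynthetic reasoning

**Unmasking the hydroxyls (25 from 24).** The three O–H bonds of 25 are traced back to three benzyl ethers in 24. Benzyl separates the future hydroxyls from the five methoxyls from the first step on, and it tolerates fluoride, carbonate bases, organolithium at low temperature and hot methoxide with copper. It is removed under neutral reducing conditions that leave the methyl ethers and the tetrasubstituted C2=C3 bond alone.

**The C8 methoxyl (24 from 23 from 22).** The C8–O bond is cut, then the C8–Br bond. In 22, C8 is the only unsubstituted carbon of ring A and is ortho to O1 and O7 and para to O5, so electrophilic bromination followed by copper-mediated exchange of the halogen for a methoxyl should place the last substituent. The C8 oxygen is not carried through the ring-forming step because two alkoxy groups flanking the aryne would leave nothing to tell C8a from C4a.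

**Ring C (22 from 21).** The O1–C2 bond is cut. In the forward sense the phenol oxygen of 21 adds to the β-carbon of the enone and the methoxyl on that carbon leaves, so ring C arrives at the pyranone oxidation level without an oxidant. The C3 methoxyl already sits on the α-carbon.

**The key disconnection (21 from 19 and 10 through 20).** The O1–C8a and C4–C4a bonds are cut together. No other cut makes the aryl–oxygen and aryl–acyl bonds in one operation with the regiochemistry set by a single neighbouring substituent. The cut is also convergent: acid 19 brings ring B and all three carbons C2, C3 and C4 with their oxygens, and silyl triflate 10 brings ring A. The forward reaction must generate aryne 20 under conditions the carboxylic acid tolerates, add the carboxylate oxygen at the carbon remote from the benzyloxy group, and pass the acyl group to the neighbouring carbon.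

**The aryne precursor (10 from 7, 6, 4, 3, 2 and 1).** The silyl and triflate groups of 10 are traced to ortho-bromophenol 7 through an oxygen-to-carbon silyl shift. Compound 7 comes from phenol 6, which is symmetric, so monobromination can give only one isomer. The phenol oxygen of 6 replaces the carboxyl carbon of acid 1 through aldehyde 4 and a Baeyer–Villiger oxidation; 2 and 3 are the benzylated ester and the alcohol on the way. The gain is that the 1,2,3-trioxygenated pattern with the methoxyl in the middle is bought ready-made in 1.

**The acid (19 from 18, 17, 16, 14 and 15; 14 from 13 and 11).** The enol ether O–methyl bond of 18 is cut back to β-ketoester 17. The C3–C4 bond of 17 is cut back to ketone 16 and a dialkyl carbonate. The C2–C1' bond of 16 is cut back to arene 14 and acid chloride 15, a Friedel–Crafts acylation at the carbon para to one methoxyl and ortho to the other. Arene 14 comes from aldehyde 11 by exchange of the formyl group for a hydroxyl (13) and benzylation.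

## Alternatives that were turned down

**Alternative 1:** The disconnection is O1–C8a alone, with ring A taken back to the acylquinone A1 (1-[4-(benzyloxy)-5-methoxy-3,6-dioxocyclohexa-1,4-dien-1-yl]-3-[5-(benzyloxy)-2,4-dimethoxyphenyl]-2-methoxypropane-1,3-dione). In the forward key step the enol oxygen of the 1,3-diketone adds to the quinone carbon that becomes C8a, and tautomerisation gives the 5,8-hydroquinone A2 (7-(benzyloxy)-2-[5-(benzyloxy)-2,4-dimethoxyphenyl]-5,8-dihydroxy-3,6-dimethoxy-4H-chromen-4-one).
- For it: the closure is redox-neutral and puts oxygen on C5 and C8 in one event. The later methylation of the C8 hydroxyl should be selective, because the C5 hydroxyl is hydrogen-bonded to the C4 carbonyl. No halogenation or copper step is needed, and on this point it is stronger than the chosen route.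
- Against it: A1 must be made by oxidising ring A while ring B, itself a para-dialkoxy arene, and an enolisable diketone are present. Acylquinones are among the most electrophilic quinones, so intermolecular conjugate additions and displacement of the benzyloxy group at the vinylogous ester carbon compete with the wanted closure. The C4–C4a ketone still has to be built beforehand on a pentaoxygenated arene, which is the problem the aryne insertion solves.
- Comparison: the chosen route pays two extra steps at the end but never exposes the electron-rich rings to an oxidant, and it makes the ketone and the aryl ether bond together.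

**Alternative 2:** The disconnection is C3–C4 and C2=C3, with C3 as a one-carbon unit. The ylide A4 ((methoxymethylidene)triphenylphosphorane) is inserted between the acid chloride and the aryl ester carbonyl of A3 (3,5-bis(benzyloxy)-2-(chlorocarbonyl)-4,6-dimethoxyphenyl 5-(benzyloxy)-2,4-dimethoxybenzoate). In the forward key step A4 is acylated by the acid chloride, and the acyl ylide then olefinates the ester carbonyl intramolecularly to close ring C. The product A5 is identical with 24.
- For it: ring C is assembled with no regiochemical question and 24 is reached directly, so the late bromination and methoxylation are saved. In the endgame it is more direct than the chosen route.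
- Against it: A3 requires a hexasubstituted salicylic acid with benzyloxy and methoxy groups alternating around the ring, which means differentiating every ring A oxygen before the coupling; this costs more steps than 10 does. The acid chloride is flanked by an acyloxy and a benzyloxy group and is hindered. A4 is a basic, non-stabilised ylide that can also attack the aryl ester, and half of it is consumed as base. The α-methoxy acyl ylide that results is stabilised and has to olefinate a deactivated dialkoxybenzoate carbonyl to give a tetrasubstituted alkene.
- Comparison: the chosen route takes its ring A from a symmetric phenol made by textbook steps and accepts two more steps after ring closure in exchange.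

**Alternative 3:** The disconnection is C4a–C5, which unrolls ring A into the chain A6 (methyl 9-[5-(benzyloxy)-2,4-dimethoxyphenyl]-2,4,8-trimethoxy-3,5,7,9-tetraoxononanoate). In the forward key step base folds the chain so that the C4a methylene attacks the ester carbon (Claisen condensation), and aromatisation gives A7 (1-[5-(benzyloxy)-2,4-dimethoxyphenyl]-2-methoxy-3-(2,4,6-trihydroxy-3,5-dimethoxyphenyl)propane-1,3-dione).
- For it: ring A is born with all five oxygens and both methoxyls, the hydroxyls at C5 and C7 need no protection, and the ring is symmetric, so either ortho hydroxyl can close ring C. In protecting-group economy it beats the chosen route.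
- Against it: A6 has four ketones and three methoxylated carbons and must be assembled by repeated acylation of polyanions. It would exist as a mixture of enols and cyclic hemiketals. Its most acidic site is the C3 methine between two ketones, which is unproductive, and aldol closures and O-cyclisation to pyranones compete with the Claisen mode.
- Comparison: the risk is spread over several steps with thin analogy, whereas the chosen route concentrates it in one step whose two partners come from standard reactions.

Key step: step 13

## Route

Assumption: the enol ether double bond of 18, 19 and 21 is drawn as E. Should O-methylation give the Z isomer or a mixture, nothing changes downstream, because this geometry is erased when ring C closes in step 14.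

**Step 1**
Reactants: 1 3,5-dihydroxy-4-methoxybenzoic acid
Product: 2 benzyl 3,5-bis(benzyloxy)-4-methoxybenzoate
Conditions: BnBr, K2CO3, DMF, 60 °C
Reagents that add atoms: benzyl bromide, BrCc1ccccc1
Why: Williamson O-alkylation of both phenols and of the carboxylate (SN2 on benzyl bromide); exhaustive benzylation removes every acidic proton before the hydride reduction.

**Step 2**
Reactants: 2 benzyl 3,5-bis(benzyloxy)-4-methoxybenzoate
Product: 3 [3,5-bis(benzyloxy)-4-methoxyphenyl]methanol
Conditions: LiAlH4, THF, 0 °C to rt
Reagents that add atoms: none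
Why: Hydride reduction of the ester to the primary alcohol; aryl benzyl ethers are inert, and the benzyl alcohol released from the ester is removed on purification.

**Step 3**
Reactants: 3 [3,5-bis(benzyloxy)-4-methoxyphenyl]methanol
Product: 4 3,5-bis(benzyloxy)-4-methoxybenzaldehyde
Conditions: MnO2, CH2Cl2, rt
Reagents that add atoms: none
Why: MnO2 oxidises benzylic alcohols selectively to aldehydes and should stop there.

**Step 4**
Reactants: 4 3,5-bis(benzyloxy)-4-methoxybenzaldehyde
Product: 6 3,5-bis(benzyloxy)-4-methoxyphenol, via aryl formate 5 (not isolated)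
Conditions: mCPBA, CH2Cl2, 0 °C to rt; then K2CO3, MeOH, rt
Reagents that add atoms: 3-chloroperoxybenzoic acid (mCPBA), O=C(OO)c1cccc(Cl)c1
Why: Baeyer–Villiger (Dakin-type) oxidation; the electron-rich aryl group migrates in the Criegee intermediate to give the aryl formate, which methanolysis cleaves to the phenol, as with other trialkoxybenzaldehydes.

**Step 5**
Reactants: 6 3,5-bis(benzyloxy)-4-methoxyphenol
Product: 7 3,5-bis(benzyloxy)-2-bromo-4-methoxyphenol
Conditions: NBS (1.0 equiv), CH2Cl2, −78 °C to 0 °C
Reagents that add atoms: N-bromosuccinimide, O=C1CCC(=O)N1Br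
Why: Electrophilic aromatic bromination of a phenol; the two free ring carbons are equivalent by symmetry and each is ortho to the hydroxyl, so one equivalent at low temperature should give a single monobromide.

**Step 6**
Reactants: 7 3,5-bis(benzyloxy)-2-bromo-4-methoxyphenol
Product: 10 3,5-bis(benzyloxy)-4-methoxy-2-(trimethylsilyl)phenyl trifluoromethanesulfonate, via aryl trimethylsilyl ether 8 (not isolated), via lithium silylphenoxide 9 (not isolated)
Conditions: HMDS, THF, 70 °C; then n-BuLi, THF, −78 °C; then Tf2O, −78 °C to rt
Reagents that add atoms: hexamethyldisilazane, C[Si](C)(C)N[Si](C)(C)C; trifluoromethanesulfonic anhydride, O=S(=O)(OS(=O)(=O)C(F)(F)F)C(F)(F)F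
Why: O-silylation, bromine–lithium exchange, 1,3 oxygen-to-carbon silyl shift (retro-Brook rearrangement) and triflation of the phenoxide, the standard one-flask route from ortho-bromophenols to ortho-silylaryl triflates; the exchange at −78 °C is faster than benzylic deprotonation.

**Step 7**
Reactants: 11 2,4-dimethoxybenzaldehyde
Product: 13 2,4-dimethoxyphenol, via aryl formate 12 (not isolated)
Conditions: mCPBA, CH2Cl2, 0 °C to rt; then K2CO3, MeOH, rt
Reagents that add atoms: 3-chloroperoxybenzoic acid (mCPBA), O=C(OO)c1cccc(Cl)c1
Why: Baeyer–Villiger (Dakin-type) oxidation; the ortho- and para-methoxylated aryl group migrates readily, and the formate is cleaved by methanolysis.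

**Step 8**
Reactants: 13 2,4-dimethoxyphenol
Product: 14 1-(benzyloxy)-2,4-dimethoxybenzene
Conditions: BnBr, K2CO3, DMF, rt
Reagents that add atoms: benzyl bromide, BrCc1ccccc1
Why: Williamson ether synthesis; the benzyl group masks the future C5' hydroxyl and turns the phenol into a plain alkoxy substituent for the acylation.

**Step 9**
Reactants: 14 1-(benzyloxy)-2,4-dimethoxybenzene; 15 methoxyacetyl chloride
Product: 16 1-[5-(benzyloxy)-2,4-dimethoxyphenyl]-2-methoxyethan-1-one
Conditions: SnCl4, CH2Cl2, −20 °C to 0 °C
Reagents that add atoms: none
Why: Friedel–Crafts acylation; C5 of 14 is para to one methoxyl and ortho to the other, the position attacked in 1,2,4-trialkoxybenzenes, and SnCl4 at low temperature should spare the benzyl ether, which is not ortho to the new carbonyl.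

**Step 10**
Reactants: 16 1-[5-(benzyloxy)-2,4-dimethoxyphenyl]-2-methoxyethan-1-one
Product: 17 methyl 3-[5-(benzyloxy)-2,4-dimethoxyphenyl]-2-methoxy-3-oxopropanoate (racemic)
Conditions: NaH, (MeO)2CO, THF, reflux; then dilute HCl
Reagents that add atoms: dimethyl carbonate, COC(=O)OC
Why: Claisen-type C-acylation of the ketone enolate by dimethyl carbonate, driven by formation of the stabilised β-ketoester enolate; the stereocentre formed is enolisable and is removed in the next step.

**Step 11**
Reactants: 17 methyl 3-[5-(benzyloxy)-2,4-dimethoxyphenyl]-2-methoxy-3-oxopropanoate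
Product: 18 methyl (E)-3-[5-(benzyloxy)-2,4-dimethoxyphenyl]-2,3-dimethoxyprop-2-enoate
Conditions: Cs2CO3, Me2SO4, DMF, 0 °C to rt
Reagents that add atoms: dimethyl sulfate, COS(=O)(=O)OC
Why: O-alkylation of a β-ketoester enolate; a loosely paired cesium enolate in a dipolar aprotic solvent should react with the hard methylating agent at oxygen, while C-methylation would have to build a fully substituted carbon between two carbonyl groups.

**Step 12**
Reactants: 18 methyl (E)-3-[5-(benzyloxy)-2,4-dimethoxyphenyl]-2,3-dimethoxyprop-2-enoate
Product: 19 (E)-3-[5-(benzyloxy)-2,4-dimethoxyphenyl]-2,3-dimethoxyprop-2-enoic acid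
Conditions: LiOH, THF/MeOH/H2O, 40 °C; then 0.5 M HCl to pH 4, 0 °C
Reagents that add atoms: lithium hydroxide, [Li+].[OH-]
Why: Ester saponification; the β-carbon is shielded by the ortho-methoxyaryl and methoxy groups, so hydroxide should attack the acyl carbon, and acidifying only to pH 4 in the cold protects the enol ether from hydrolysis.

**Step 13**
Reactants: 19 (E)-3-[5-(benzyloxy)-2,4-dimethoxyphenyl]-2,3-dimethoxyprop-2-enoic acid; 10 3,5-bis(benzyloxy)-4-methoxy-2-(trimethylsilyl)phenyl trifluoromethanesulfonate
Product: 21 (E)-1-[4,6-bis(benzyloxy)-2-hydroxy-5-methoxyphenyl]-3-[5-(benzyloxy)-2,4-dimethoxyphenyl]-2,3-dimethoxyprop-2-en-1-one, via aryne 20 (not isolated)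
Conditions: CsF, THF, 125 °C, sealed tube
Reagents that add atoms: none
Why: CsF deprotonates 19 and, by attack on silicon, expels triflate from 10 to give aryne 20; the carboxylate oxygen adds to the aryne carbon remote from the flanking benzyloxy group (future C8a), so that the aryl anion develops on the carbon next to that oxygen (future C4a), where the C–O dipole stabilises it. The anion then attacks the adjacent ester carbonyl in a 4-exo-trig manner to give a benzoxete alkoxide, which opens to the ortho-acylphenoxide; the net result is insertion of the aryne into the acyl C–O bond, formally an anionic 1,3 oxygen-to-carbon acyl shift. The closest known reaction type is the insertion of arynes into the C–O bond of carboxylic acids to give ortho-hydroxyaryl ketones, applied here to a β-alkoxyacrylic acid. No ring remains closed, since the four-membered ring is only a transient, and no stereocentre is formed. Two selectivities are needed: the regiochemistry of addition, secured by the single alkoxy group at C5 against hydrogen at C8, and acyl transfer in preference to protonation of the aryl anion or its conjugate attack on the β-carbon, favoured by aprotic THF at high temperature and by the nearness of the carbonyl carbon. The benzyl ethers and the enol ether are inert to fluoride; should the phenoxide begin to close onto the enol ether in the flask, that material converges with the rest in step 14.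

**Step 14**
Reactants: 21 (E)-1-[4,6-bis(benzyloxy)-2-hydroxy-5-methoxyphenyl]-3-[5-(benzyloxy)-2,4-dimethoxyphenyl]-2,3-dimethoxyprop-2-en-1-one
Product: 22 5,7-bis(benzyloxy)-2-[5-(benzyloxy)-2,4-dimethoxyphenyl]-3,6-dimethoxy-4H-chromen-4-one
Conditions: K2CO3, DMF, 60 °C
Reagents that add atoms: none
Why: Intramolecular oxa-Michael addition–elimination: 6-endo-trig attack of the phenoxide on the β-carbon and E1cB loss of methoxide give the pyranone at the right oxidation level; the alkene geometry is lost at the sp3 intermediate.

**Step 15**
Reactants: 22 5,7-bis(benzyloxy)-2-[5-(benzyloxy)-2,4-dimethoxyphenyl]-3,6-dimethoxy-4H-chromen-4-one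
Product: 23 5,7-bis(benzyloxy)-2-[5-(benzyloxy)-2,4-dimethoxyphenyl]-8-bromo-3,6-dimethoxy-4H-chromen-4-one
Conditions: NBS, DMF, 0 °C to rt
Reagents that add atoms: N-bromosuccinimide, O=C1CCC(=O)N1Br
Why: Electrophilic aromatic bromination; C8 is the only free carbon of ring A and is ortho to O1 and O7 and para to O5, whereas on ring B C3' is crowded between two methoxyls and C6' is activated by one oxygen only.

**Step 16**
Reactants: 23 5,7-bis(benzyloxy)-2-[5-(benzyloxy)-2,4-dimethoxyphenyl]-8-bromo-3,6-dimethoxy-4H-chromen-4-one
Product: 24 5,7-bis(benzyloxy)-2-[5-(benzyloxy)-2,4-dimethoxyphenyl]-3,6,8-trimethoxy-4H-chromen-4-one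
Conditions: NaOMe, CuBr, DMF/MeOH, 110 °C
Reagents that add atoms: sodium methoxide, [Na+].[O-]C
Why: Copper-mediated (Ullmann-type) exchange of an aryl bromide for methoxide, the established way to turn 8-bromoflavones into 8-methoxyflavones; benzyl and methyl ethers are stable to these conditions.

**Step 17**
Reactants: 24 5,7-bis(benzyloxy)-2-[5-(benzyloxy)-2,4-dimethoxyphenyl]-3,6,8-trimethoxy-4H-chromen-4-one
Product: 25 5,7-dihydroxy-2-(5-hydroxy-2,4-dimethoxyphenyl)-3,6,8-trimethoxy-4H-chromen-4-one
Conditions: H2 (1 atm), Pd/C, EtOAc/MeOH, rt
Reagents that add atoms: none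
Why: Hydrogenolysis of the three benzyl ethers; the methyl ethers are untouched, and the tetrasubstituted C2=C3 bond of the pyranone should not be reduced at ambient pressure and temperature.

## Compound list

1 | 3,5-dihydroxy-4-methoxybenzoic acid | COc1c(O)cc(C(=O)O)cc1O | starting material
2 | benzyl 3,5-bis(benzyloxy)-4-methoxybenzoate | COc1c(OCc2ccccc2)cc(C(=O)OCc2ccccc2)cc1OCc1ccccc1 | intermediate
3 | [3,5-bis(benzyloxy)-4-methoxyphenyl]methanol | COc1c(OCc2ccccc2)cc(CO)cc1OCc1ccccc1 | intermediate
4 | 3,5-bis(benzyloxy)-4-methoxybenzaldehyde | COc1c(OCc2ccccc2)cc(C=O)cc1OCc1ccccc1 | intermediate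
5 | 3,5-bis(benzyloxy)-4-methoxyphenyl formate | COc1c(OCc2ccccc2)cc(OC=O)cc1OCc1ccccc1 | intermediate
6 | 3,5-bis(benzyloxy)-4-methoxyphenol | COc1c(OCc2ccccc2)cc(O)cc1OCc1ccccc1 | intermediate
7 | 3,5-bis(benzyloxy)-2-bromo-4-methoxyphenol | COc1c(OCc2ccccc2)cc(O)c(Br)c1OCc1ccccc1 | intermediate
8 | [3,5-bis(benzyloxy)-2-bromo-4-methoxyphenoxy]trimethylsilane | COc1c(OCc2ccccc2)cc(O[Si](C)(C)C)c(Br)c1OCc1ccccc1 | intermediate
9 | lithium 3,5-bis(benzyloxy)-4-methoxy-2-(trimethylsilyl)phenoxide | COc1c(OCc2ccccc2)cc([O-])c([Si](C)(C)C)c1OCc1ccccc1.[Li+] | intermediate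
10 | 3,5-bis(benzyloxy)-4-methoxy-2-(trimethylsilyl)phenyl trifluoromethanesulfonate | COc1c(OCc2ccccc2)cc(OS(=O)(=O)C(F)(F)F)c([Si](C)(C)C)c1OCc1ccccc1 | intermediate
11 | 2,4-dimethoxybenzaldehyde | COc1ccc(C=O)c(OC)c1 | starting material
12 | 2,4-dimethoxyphenyl formate | COc1ccc(OC=O)c(OC)c1 | intermediate
13 | 2,4-dimethoxyphenol | COc1ccc(O)c(OC)c1 | intermediate
14 | 1-(benzyloxy)-2,4-dimethoxybenzene | COc1ccc(OCc2ccccc2)c(OC)c1 | intermediate
15 | methoxyacetyl chloride | COCC(=O)Cl | starting material
16 | 1-[5-(benzyloxy)-2,4-dimethoxyphenyl]-2-methoxyethan-1-one | COCC(=O)c1cc(OCc2ccccc2)c(OC)cc1OC | intermediate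
17 | methyl 3-[5-(benzyloxy)-2,4-dimethoxyphenyl]-2-methoxy-3-oxopropanoate (racemic) | COC(C(=O)OC)C(=O)c1cc(OCc2ccccc2)c(OC)cc1OC | intermediate
18 | methyl (E)-3-[5-(benzyloxy)-2,4-dimethoxyphenyl]-2,3-dimethoxyprop-2-enoate | CO/C(=C(/OC)C(=O)OC)c1cc(OCc2ccccc2)c(OC)cc1OC | intermediate
19 | (E)-3-[5-(benzyloxy)-2,4-dimethoxyphenyl]-2,3-dimethoxyprop-2-enoic acid | CO/C(=C(/OC)C(=O)O)c1cc(OCc2ccccc2)c(OC)cc1OC | intermediate
20 | 3,5-bis(benzyloxy)-4-methoxybenzyne (1,2-didehydrobenzene) | COC1=C(OCc2ccccc2)C#CC=C1OCc1ccccc1 | intermediate
21 | (E)-1-[4,6-bis(benzyloxy)-2-hydroxy-5-methoxyphenyl]-3-[5-(benzyloxy)-2,4-dimethoxyphenyl]-2,3-dimethoxyprop-2-en-1-one | CO/C(=C(/OC)C(=O)c1c(O)cc(OCc2ccccc2)c(OC)c1OCc1ccccc1)c1cc(OCc2ccccc2)c(OC)cc1OC | intermediate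
22 | 5,7-bis(benzyloxy)-2-[5-(benzyloxy)-2,4-dimethoxyphenyl]-3,6-dimethoxy-4H-chromen-4-one | COc1cc(OC)c(-c2oc3cc(OCc4ccccc4)c(OC)c(OCc4ccccc4)c3c(=O)c2OC)cc1OCc1ccccc1 | intermediate
23 | 5,7-bis(benzyloxy)-2-[5-(benzyloxy)-2,4-dimethoxyphenyl]-8-bromo-3,6-dimethoxy-4H-chromen-4-one | COc1cc(OC)c(-c2oc3c(Br)c(OCc4ccccc4)c(OC)c(OCc4ccccc4)c3c(=O)c2OC)cc1OCc1ccccc1 | intermediate
24 | 5,7-bis(benzyloxy)-2-[5-(benzyloxy)-2,4-dimethoxyphenyl]-3,6,8-trimethoxy-4H-chromen-4-one | COc1cc(OC)c(-c2oc3c(OC)c(OCc4ccccc4)c(OC)c(OCc4ccccc4)c3c(=O)c2OC)cc1OCc1ccccc1 | intermediate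
25 | 5,7-dihydroxy-2-(5-hydroxy-2,4-dimethoxyphenyl)-3,6,8-trimethoxy-4H-chromen-4-one | COc1cc(OC)c(-c2oc3c(OC)c(O)c(OC)c(O)c3c(=O)c2OC)cc1O | target

## Step count and risk

Total step count: 17. Longest linear sequence: 11 steps (steps 1 to 6 or steps 7 to 12, followed by steps 13 to 17).

**Step 13 (key step).** The aryl anion formed after oxygen addition may be protonated before the acyl group shifts, so that only O-arylation occurs. The acyl shift may also be slow, because the β-methoxyl feeds electron density into the acyl carbon, and methoxide released by early ring closure may consume aryne. Fallback: the same two bonds are made stepwise without an aryne. Bromophenol 7 is esterified with acid 19 (EDC, DMAP, CH2Cl2) to the 2-bromoaryl ester F1. Bromine–lithium exchange on F1 (n-BuLi, THF, −100 °C) should give an aryllithium that attacks the neighbouring ester carbonyl, a halogen–metal-exchange-induced anionic Fries shift. The resulting phenoxide is protonated on work-up to 21, where the route is rejoined.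

**Step 15.** Chemoselectivity between two electron-rich rings may be poor, with bromination at C3' of ring B alongside or in place of C8. Fallback: bromination is moved ahead of ring closure, where the free phenol makes the future C8 by far the most reactive position. Compound 21 is treated with NBS at −78 °C to give the bromo hydroxy ketone F2, and F2 is closed with K2CO3 in DMF as in step 14 to give 23.

**Step 16.** The bromide at C8 sits between two oxygen-bearing carbons, so substitution may stall and reductive loss of bromine may take over. Hot methoxide may also add at C2 and open the pyranone. Fallback: the C8–O bond is made by boron oxidation and the methyl group by O-alkylation. Compound 23 undergoes Miyaura borylation (Pd(OAc)2, SPhos, B2pin2, KOAc, dioxane, 100 °C) to the 8-boronate F3. Oxidation (NaBO3, THF/H2O, rt) gives the 8-hydroxychromone F4, and methylation (MeI, K2CO3, acetone) gives 24.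

**Step 11.** Methylation may occur at carbon instead of oxygen, and the enol ether geometry is not controlled. Fallback: the enol ether is made under acid catalysis through a ketal instead of through an enolate. Compound 17 is heated with trimethyl orthoformate and catalytic H2SO4 in MeOH to give the dimethyl ketal F5, which should lose methanol on continued heating with acid to give 18.

**Step 12.** The enol ether may be lost on acidification (hydrolysis to the β-keto acid and decarboxylation), or hydroxide may displace the β-methoxyl. Fallback: the free acid is not isolated. Compound 18 is cleaved under anhydrous conditions with KOSiMe3 in THF to the potassium carboxylate F6, which is dried and used directly with 10 and CsF under the conditions of step 13. The carboxylate is the species that adds to the aryne in any case, and aqueous work-up gives 21.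

**Step 9.** The methoxyacetyl cation may lose carbon monoxide and alkylate the ring, or the Lewis acid may cleave the benzyl ether. Fallback: the side chain is built from the aldehyde without a Lewis acid. Compound 14 is formylated (POCl3, DMF, Vilsmeier–Haack) to the aldehyde F7. Addition of the lithium enolate of methyl methoxyacetate (LDA, THF, −78 °C) gives the aldol F8 as a mixture of diastereomers, and oxidation with Dess–Martin periodinane gives 17.

## Further compounds

F1 | step 13 | 3,5-bis(benzyloxy)-2-bromo-4-methoxyphenyl (E)-3-[5-(benzyloxy)-2,4-dimethoxyphenyl]-2,3-dimethoxyprop-2-enoate | CO/C(=C(/OC)C(=O)Oc1cc(OCc2ccccc2)c(OC)c(OCc2ccccc2)c1Br)c1cc(OCc2ccccc2)c(OC)cc1OC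
F2 | step 15 | (E)-1-[4,6-bis(benzyloxy)-3-bromo-2-hydroxy-5-methoxyphenyl]-3-[5-(benzyloxy)-2,4-dimethoxyphenyl]-2,3-dimethoxyprop-2-en-1-one | CO/C(=C(/OC)C(=O)c1c(O)c(Br)c(OCc2ccccc2)c(OC)c1OCc1ccccc1)c1cc(OCc2ccccc2)c(OC)cc1OC
F3 | step 16 | 5,7-bis(benzyloxy)-2-[5-(benzyloxy)-2,4-dimethoxyphenyl]-3,6-dimethoxy-8-(4,4,5,5-tetramethyl-1,3,2-dioxaborolan-2-yl)-4H-chromen-4-one | COc1cc(OC)c(-c2oc3c(B4OC(C)(C)C(C)(C)O4)c(OCc4ccccc4)c(OC)c(OCc4ccccc4)c3c(=O)c2OC)cc1OCc1ccccc1
F4 | step 16 | 5,7-bis(benzyloxy)-2-[5-(benzyloxy)-2,4-dimethoxyphenyl]-8-hydroxy-3,6-dimethoxy-4H-chromen-4-one | COc1cc(OC)c(-c2oc3c(O)c(OCc4ccccc4)c(OC)c(OCc4ccccc4)c3c(=O)c2OC)cc1OCc1ccccc1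
F5 | step 11 | methyl 3-[5-(benzyloxy)-2,4-dimethoxyphenyl]-2,3,3-trimethoxypropanoate | COC(C(=O)OC)C(OC)(OC)c1cc(OCc2ccccc2)c(OC)cc1OC
F6 | step 12 | potassium (E)-3-[5-(benzyloxy)-2,4-dimethoxyphenyl]-2,3-dimethoxyprop-2-enoate | CO/C(=C(/OC)C(=O)[O-])c1cc(OCc2ccccc2)c(OC)cc1OC.[K+]
F7 | step 9 | 5-(benzyloxy)-2,4-dimethoxybenzaldehyde | COc1cc(OC)c(C=O)cc1OCc1ccccc1
F8 | step 9 | methyl 3-[5-(benzyloxy)-2,4-dimethoxyphenyl]-3-hydroxy-2-methoxypropanoate (mixture of diastereomers) | COC(C(=O)OC)C(O)c1cc(OCc2ccccc2)c(OC)cc1OC
A1 | alternative 1 | 1-[4-(benzyloxy)-5-methoxy-3,6-dioxocyclohexa-1,4-dien-1-yl]-3-[5-(benzyloxy)-2,4-dimethoxyphenyl]-2-methoxypropane-1,3-dione | COC1=C(OCc2ccccc2)C(=O)C=C(C(=O)C(OC)C(=O)c2cc(OCc3ccccc3)c(OC)cc2OC)C1=O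
A2 | alternative 1 | 7-(benzyloxy)-2-[5-(benzyloxy)-2,4-dimethoxyphenyl]-5,8-dihydroxy-3,6-dimethoxy-4H-chromen-4-one | COc1cc(OC)c(-c2oc3c(O)c(OCc4ccccc4)c(OC)c(O)c3c(=O)c2OC)cc1OCc1ccccc1
A3 | alternative 2 | 3,5-bis(benzyloxy)-2-(chlorocarbonyl)-4,6-dimethoxyphenyl 5-(benzyloxy)-2,4-dimethoxybenzoate | COc1cc(OC)c(C(=O)Oc2c(OC)c(OCc3ccccc3)c(OC)c(OCc3ccccc3)c2C(=O)Cl)cc1OCc1ccccc1
A4 | alternative 2 | (methoxymethylidene)triphenylphosphorane | COC=P(c1ccccc1)(c1ccccc1)c1ccccc1
A5 | alternative 2 | 5,7-bis(benzyloxy)-2-[5-(benzyloxy)-2,4-dimethoxyphenyl]-3,6,8-trimethoxy-4H-chromen-4-one | COc1cc(OC)c(-c2oc3c(OC)c(OCc4ccccc4)c(OC)c(OCc4ccccc4)c3c(=O)c2OC)cc1OCc1ccccc1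
A6 | alternative 3 | methyl 9-[5-(benzyloxy)-2,4-dimethoxyphenyl]-2,4,8-trimethoxy-3,5,7,9-tetraoxononanoate | COC(=O)C(OC)C(=O)C(OC)C(=O)CC(=O)C(OC)C(=O)c1cc(OCc2ccccc2)c(OC)cc1OC
A7 | alternative 3 | 1-[5-(benzyloxy)-2,4-dimethoxyphenyl]-2-methoxy-3-(2,4,6-trihydroxy-3,5-dimethoxyphenyl)propane-1,3-dione | COc1c(O)c(OC)c(O)c(C(=O)C(OC)C(=O)c2cc(OCc3ccccc3)c(OC)cc2OC)c1O
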